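## Retrosynthetic overview

1. 14 ⇐ 12: the hindered 8α-OH is formylated last, because the formate would not survive organolithium or aqueous acid steps.
2. 12 ⇐ 11 ⇐ 10: the acid comes from the aldehyde, which is carried as a Z-enecarbamate.
3. Key disconnection C12–C13: iodide 4 (C12 is the former lactone carbonyl carbon of 1) plus the chiral homoenolate equivalent 9. In 9, C13 is β to the latent C15 carbonyl and is made nucleophilic by sparteine-mediated lithiation of 8. This one step joins the C16 and C4 pieces and sets 13S.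
4. 4 ⇐ 2 ⇐ (+)-sclareolide 1, which supplies C5, C8, C9 and C10 in the correct configuration.
5. Rings: none is formed. The trans-decalin is bought with 1, and only its lactone ring is opened (step 1).

Assumption: (−)-sparteine is taken to give 13S, by analogy with the known topicity (anti attack at the γ-carbon) of (E)-3-substituted N-Boc-N-(4-methoxyphenyl)allylamines; the sense is checked at 12, and (+)-sparteine, also sold, has the mirror-image topicity.

## Route

Step 1
Reactants: 1 (+)-sclareolide
Product: 2 13,14,15,16-tetranorlabdane-8α,12-diol (ambradiol)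
Conditions: LiAlH4, THF, 0 °C to rt
Reagents that add atoms: none
Why: LiAlH4 hydride reduction of the lactone opens it to the 1,4-diol without touching C5, C8, C9 or C10, so all four ring stereocentres are carried over from 1.

Step 2
Reactants: 2 13,14,15,16-tetranorlabdane-8α,12-diol
Product: 4 12-iodo-8α-(trimethylsilyloxy)-13,14,15,16-tetranorlabdane, via iodo alcohol 3 (not isolated)
Conditions: PPh3, imidazole (5 equiv), I2, CH2Cl2, 0 °C, 30 min; then TMSCl, 0 °C to rt
Reagents that add atoms: iodine, II; chlorotrimethylsilane, C[Si](C)(C)Cl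
Why: The Appel-type (Garegg–Samuelsson) iodination is SN2 and takes only the primary C12–OH, and silylation of the tertiary O8 by TMS-imidazole formed in the same flask blocks the 5-exo Williamson closure to the cyclic ether before any strong base is met; no stereocentre is touched.

Step 3
Reactants: 5 tert-butyl (4-methoxyphenyl)carbamate; 6 (E)-1-bromobut-2-ene
Product: 8 tert-butyl [(E)-but-2-en-1-yl](4-methoxyphenyl)carbamate, via sodium carbamate 7 (not isolated)
Conditions: NaH, DMF, 0 °C; then 6, 0 °C to rt; AgNO3–SiO2 chromatography to E > 98%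
Reagents that add atoms: none
Why: SN2 N-alkylation of the carbamate anion at the primary allylic carbon keeps the E-alkene, which later fixes the exo position of the methyl group in the allyllithium; no stereocentre is formed.

Step 4
Reactants: 8 tert-butyl [(E)-but-2-en-1-yl](4-methoxyphenyl)carbamate (1.3 equiv); 4 12-iodo-8α-(trimethylsilyloxy)-13,14,15,16-tetranorlabdane
Product: 10 tert-butyl (4-methoxyphenyl)[(13S,14Z)-8α-(trimethylsilyloxy)labd-14-en-15-yl]carbamate, via allyllithium sparteine complex 9 (not isolated)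
Conditions: (−)-sparteine, n-BuLi, toluene, −78 °C, 1 h; then 4, −78 °C, 6 h, to −60 °C; MeOH quench
Reagents that add atoms: none
Why: Sparteine-mediated asymmetric deprotonation (Hoppe–Beak type) gives the Boc-chelated, configurationally stable 1-aminoallyllithium 9, a chiral homoenolate equivalent, whose γ-carbon (C13, normally the electrophilic β-carbon of a crotonate unit) displaces iodide from C12 (the former electrophilic lactone carbon) anti to lithium (SE2′ on the allyl unit, SN2 on the iodide), so 13S is set under reagent control and the Z-enecarbamate holds C15 at the aldehyde level.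

Step 5
Reactants: 10 tert-butyl (4-methoxyphenyl)[(13S,14Z)-8α-(trimethylsilyloxy)labd-14-en-15-yl]carbamate
Product: 11 (13S)-8α-hydroxylabdan-15-al
Conditions: 2 M aq HCl, THF, 0 °C to rt
Reagents that add atoms: water, O
Why: Acid hydrolysis of the enecarbamate (C14 protonation to an N-acyliminium ion, water capture, loss of carbamate 5) unmasks the aldehyde while the same acid cleaves the labile TMS ether, and C13 sits β to the new carbonyl, so it cannot enolise or epimerise.

Step 6
Reactants: 11 (13S)-8α-hydroxylabdan-15-al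
Product: 12 (13S)-8α-hydroxylabdan-15-oic acid
Conditions: NaClO2, NaH2PO4, 2-methyl-2-butene, t-BuOH/H2O, rt
Reagents that add atoms: sodium chlorite, [Na+].[O-]Cl=O
Why: Pinnick oxidation converts only the aldehyde to the acid at pH about 4, leaving the tertiary alcohol and every stereocentre untouched.

Step 7
Reactants: 12 (13S)-8α-hydroxylabdan-15-oic acid
Product: 14 (13S)-8α-formyloxylabdan-15-oic acid (target), via mixed formic anhydride 13 (not isolated)
Conditions: acetic formic anhydride (excess, in portions), pyridine, CH2Cl2, 0 °C to rt; then H2O/THF, rt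
Reagents that add atoms: acetic formic anhydride, CC(=O)OC=O
Why: In this O-acylation with a mixed anhydride the small, more electrophilic formyl carbon is transferred to the hindered equatorial 8α-OH in preference to acetyl, the basic medium avoids E1 loss of O8, the C8–O bond is never broken (retention), and the carboxyl group is only transiently tied up as anhydride 13, which water cleaves at its formyl carbon.

## Compound list

1 | (+)-sclareolide, (3aR,5aS,9aS,9bR)-3a,6,6,9a-tetramethyldecahydronaphtho[2,1-b]furan-2(1H)-one | O=C1C[C@@H]2[C@@]3(C)CCCC(C)(C)[C@@H]3CC[C@@]2(C)O1 | starting material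
2 | 13,14,15,16-tetranorlabdane-8α,12-diol, (1R,2R,4aS,8aS)-1-(2-hydroxyethyl)-2,5,5,8a-tetramethyldecahydronaphthalen-2-ol | OCC[C@@H]1[C@@]2(C)CCCC(C)(C)[C@@H]2CC[C@@]1(C)O | intermediate
3 | 12-iodo-13,14,15,16-tetranorlabdan-8α-ol | ICC[C@@H]1[C@@]2(C)CCCC(C)(C)[C@@H]2CC[C@@]1(C)O | intermediate
4 | 12-iodo-8α-(trimethylsilyloxy)-13,14,15,16-tetranorlabdane | ICC[C@@H]1[C@@]2(C)CCCC(C)(C)[C@@H]2CC[C@@]1(C)O[Si](C)(C)C | intermediate
5 | tert-butyl (4-methoxyphenyl)carbamate (N-Boc-p-anisidine) | COc1ccc(NC(=O)OC(C)(C)C)cc1 | starting material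
6 | (E)-1-bromobut-2-ene (trans-crotyl bromide) | C/C=C/CBr | starting material
7 | sodium tert-butyl (4-methoxyphenyl)carbamate-N-ide | COc1ccc([N-]C(=O)OC(C)(C)C)cc1.[Na+] | intermediate
8 | tert-butyl [(E)-but-2-en-1-yl](4-methoxyphenyl)carbamate | C/C=C/CN(C(=O)OC(C)(C)C)c1ccc(OC)cc1 | intermediate
9 | (1R,2E)-1-[Boc(4-methoxyphenyl)amino]but-2-enyllithium, (−)-sparteine complex (drawn as the σ-form, ligand omitted) | [Li][C@@H](N(C(=O)OC(C)(C)C)c1ccc(OC)cc1)/C=C/C | intermediate
10 | tert-butyl (4-methoxyphenyl)[(13S,14Z)-8α-(trimethylsilyloxy)labd-14-en-15-yl]carbamate | C[C@@H](CC[C@@H]1[C@@]2(C)CCCC(C)(C)[C@@H]2CC[C@@]1(C)O[Si](C)(C)C)/C=C\N(C(=O)OC(C)(C)C)c1ccc(OC)cc1 | intermediate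
11 | (13S)-8α-hydroxylabdan-15-al | C[C@@H](CC[C@@H]1[C@@]2(C)CCCC(C)(C)[C@@H]2CC[C@@]1(C)O)CC=O | intermediate
12 | (13S)-8α-hydroxylabdan-15-oic acid | C[C@@H](CC[C@@H]1[C@@]2(C)CCCC(C)(C)[C@@H]2CC[C@@]1(C)O)CC(=O)O | intermediate
13 | (13S)-8α-formyloxylabdan-15-oic formic anhydride | C[C@@H](CC[C@@H]1[C@@]2(C)CCCC(C)(C)[C@@H]2CC[C@@]1(C)OC=O)CC(=O)OC=O | intermediate
14 | (13S)-8α-formyloxylabdan-15-oic acid, (3S)-5-[(1R,2R,4aS,8aS)-2-(formyloxy)-2,5,5,8a-tetramethyldecahydronaphthalen-1-yl]-3-methylpentanoic acid | C[C@@H](CC[C@@H]1[C@@]2(C)CCCC(C)(C)[C@@H]2CC[C@@]1(C)OC=O)CC(=O)O | target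

## Step count and risks

- **Total steps:** 7.
- **Longest linear sequence:** 6 (1 → 2 → 4 → 10 → 11 → 12 → 14).
- **Minor 13-epimer:** any that forms in step 4 is removed by recrystallisation of 12.

**Step 4 (highest risk).**
- An unactivated primary iodide may react too slowly at −78 °C.
- Warming erodes the configurational stability of 9.
- Some α-alkylation is possible.
- Fallback, from 4 back to 12: keep the C12–C13 bond, swap the roles of the two carbons and buy the stereocentre. Magnesium insertion into 4 (Mg, Et2O) gives the Grignard reagent F1. Under CuBr·SMe2 catalysis in THF/Me2S at −30 °C, it opens commercial (S)-β-butyrolactone (C[C@H]1CC(=O)O1) at the methyl-bearing carbon. This is alkyl–oxygen cleavage by SN2 with inversion, and it gives the O-silylated acid F2 with 13S. Stirring with dilute HCl in THF removes the silyl group and returns to 12, bypassing 10 and 11.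

**Step 2.**
- Iodo alcohol 3 can close to the 8,12-cyclic ether.
- The tertiary OH may silylate too slowly in the Appel mixture.
- Fallback, from 2 back to 4: block O8 before C12 carries a leaving group. Exhaustive silylation of 2 (TMSCl, imidazole, DMF) gives the bis-silyl ether F3. K2CO3 in MeOH at 0 °C cleaves only the unhindered primary silyl ether and gives the mono-protected alcohol F4. Appel iodination of F4 (PPh3, imidazole, I2), which can no longer cyclise, gives 4.

**Step 7.**
- The hindered tertiary alcohol may be formylated only partly while the free carboxyl group consumes reagent.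
- The polar acids 12 and 14 are hard to separate.
- Fallback, from 12 back to 14: mask the acid first. BnBr with K2CO3 in DMF gives the benzyl ester F5. With the carboxyl group blocked, formic acid itself can be activated (HCO2H, DCC, DMAP, CH2Cl2, Steglich-type). This is not possible on 12, which would activate its own carboxyl group. The product is the formate benzyl ester F6, which separates from recyclable F5 on silica. Neutral hydrogenolysis (H2, Pd/C, EtOAc) frees the acid without touching the formate and gives 14.

## Further compounds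

F1 | step 4 | [8α-(trimethylsilyloxy)-13,14,15,16-tetranorlabdan-12-yl]magnesium iodide | I[Mg]CC[C@@H]1[C@@]2(C)CCCC(C)(C)[C@@H]2CC[C@@]1(C)O[Si](C)(C)C
F2 | step 4 | (13S)-8α-(trimethylsilyloxy)labdan-15-oic acid | C[C@@H](CC[C@@H]1[C@@]2(C)CCCC(C)(C)[C@@H]2CC[C@@]1(C)O[Si](C)(C)C)CC(=O)O
F3 | step 2 | 8α,12-bis(trimethylsilyloxy)-13,14,15,16-tetranorlabdane | C[Si](C)(C)OCC[C@@H]1[C@@]2(C)CCCC(C)(C)[C@@H]2CC[C@@]1(C)O[Si](C)(C)C
F4 | step 2 | 8α-(trimethylsilyloxy)-13,14,15,16-tetranorlabdan-12-ol | OCC[C@@H]1[C@@]2(C)CCCC(C)(C)[C@@H]2CC[C@@]1(C)O[Si](C)(C)C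
F5 | step 7 | benzyl (13S)-8α-hydroxylabdan-15-oate | C[C@@H](CC[C@@H]1[C@@]2(C)CCCC(C)(C)[C@@H]2CC[C@@]1(C)O)CC(=O)OCc1ccccc1
F6 | step 7 | benzyl (13S)-8α-formyloxylabdan-15-oate | C[C@@H](CC[C@@H]1[C@@]2(C)CCCC(C)(C)[C@@H]2CC[C@@]1(C)OC=O)CC(=O)OCc1ccccc1
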